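**Retrosynthetic overview**
- Aryl–vinyl bond: Mizoroki–Heck coupling of the terpenyl acrylate with 5-bromo-2-methoxyphenol (two steps from catechol). Ester C–O bond: acryloylation of the secondary hydroxyl of eudesmane-4β,6β-diol.
- Diol: syn-selective reduction of trans-fused 4β-hydroxyeudesman-6-one, whose C4, C5 and C7 centres are set by retro-aldol/aldol equilibration.
- Ring B (key step): one-carbon ring expansion of a cyclopentanone to the α-isopropylcyclohexanone, the ring CH2 shifting onto an isobutylidene carbon (from 2-methylpropanal) with loss of N2.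
- Ring A: intramolecular aldol of (R)-3-methyl-3-(4-oxopentyl)cyclopentanone. Quaternary carbon: copper-catalysed asymmetric conjugate addition to 3-methylcyclopent-2-enone.
- Ring order: purchased five-membered ring, then ring A by aldol, then the five-membered ring is expanded to ring B; the arene is purchased.

Assumption: decalin carbons carry eudesmane numbers at every stage (C4 carbinol, C5/C10 ring fusion, C6 carbonyl or ester carbon, C7 isopropyl carbon), β is the face of the C10 methyl, and reagent solutions made in a second flask (Grignard reagent, diazoalkane) belong to the step that uses them.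

**Step 1**
Reactants: 1 3-methylcyclopent-2-en-1-one; 2 2-(3-chloropropyl)-2-methyl-1,3-dioxolane
Product: 5 (3R)-3-methyl-3-(4-oxopentyl)cyclopentan-1-one, via Grignard reagent 3 (not isolated), via acetal ketone 4 (not isolated)
Conditions: 2, Mg, THF, 50 °C; then 1, Cu(OTf)2 (3 mol %), chiral 4,5-diphenylimidazolinium chloride (NHC precursor, 4 mol %), Et2O, −30 °C; 1 M HCl, THF, rt
Reagents that add atoms: water, O
Why: Copper–NHC-catalysed asymmetric conjugate addition of a Grignard reagent to a β,β-disubstituted cyclic enone builds the quaternary carbon, the ligand enantiomer being chosen to deliver the alkyl group to the Re face of C3 (R centre, the future C10), and the acidic work-up hydrolyses the dioxolane.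

**Step 2**
Reactants: 5 (3R)-3-methyl-3-(4-oxopentyl)cyclopentan-1-one
Product: 6 (3aR,7R,7aS)-7-hydroxy-3a,7-dimethyloctahydro-1H-inden-1-one
Conditions: KOH (0.1 equiv), MeOH, 0 °C
Reagents that add atoms: none
Why: Reversible base-catalysed intramolecular aldol addition (6-enolexo-exo-trig) of the enolate lying between the ring carbonyl and the quaternary carbon closes ring A; under thermodynamic control the fusion is cis (the stable arrangement of a hydrindan-1-one with an angular methyl) and the hydroxyl lies anti to the angular methyl, hydrogen-bonded to the ketone with the C4 methyl equatorial, and because both centres are re-equilibrated in step 4 any minor isomers converge.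

**Step 3**
Reactants: 6 (3aR,7R,7aS)-7-hydroxy-3a,7-dimethyloctahydro-1H-inden-1-one; 7 2-methylpropanal
Product: 10 (2RS,4aR,8R,8aS)-8-hydroxy-4a,8-dimethyl-2-(propan-2-yl)octahydronaphthalen-1(2H)-one, via isobutyraldehyde hydrazone 8 (not isolated), via 1-diazo-2-methylpropane 9 (not isolated)
Conditions: 7, N2H4·H2O, 0 °C, then MnO2, CH2Cl2, −20 °C, cold filtration (solution of 9); added slowly to 6, Sc(OTf)3 (10 mol %), toluene, −78 → −30 °C
Reagents that add atoms: none
Why: Proposed new method: a hydroxyl-assisted Sc(OTf)3-catalysed insertion of an isobutylidene unit from a branched alkyl diazomethane into the C(O)–CH2 bond of a free β-hydroxy cyclopentanone, in which the ketone and the neighbouring tertiary hydroxyl hold the Lewis acid in a six-membered chelate, the diazo carbon adds to the activated carbonyl from the convex face, and in the diazonium betaine the unhindered ring CH2 (C8) rather than the methine flanked by two fully substituted carbons (C5) migrates antiperiplanar to the departing N2, so that C4 and C5 are untouched and the new C7 centre (formed as a mixture) is set in step 4; the closest known reaction type is the Lewis-acid-catalysed diazoalkane–cycloalkanone homologation (Büchner–Curtius–Schlotterbeck or Tiffeneau–Demjanov-type ring expansion), known for aryl and simple alkyl diazomethanes on ketones without a free β-hydroxyl.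

**Step 4**
Reactants: 10 (2RS,4aR,8R,8aS)-8-hydroxy-4a,8-dimethyl-2-(propan-2-yl)octahydronaphthalen-1(2H)-one
Product: 12 (1R,2S,4aR,8S,8aS)-4a,8-dimethyl-2-(propan-2-yl)decahydronaphthalene-1,8-diol, via trans-fused ketol 11 (not isolated)
Conditions: KOt-Bu (0.2 equiv), THF, 0 °C → rt; AcOH (0.2 equiv); then Et2BOMe, NaBH4, THF/MeOH, −78 → −20 °C; MeOH work-up
Reagents that add atoms: none
Why: Catalytic base equilibrates C4 and C5 by retro-aldol/aldol and C7 by enolisation to the trans-fused ketol 11, the only isomer that is an all-chair decalin with the isopropyl and the C4 methyl equatorial and the axial hydroxyl bridged to the ketone (the cis-fused isomers must either push a C4 substituent into the concave face or give up that bridge), and Narasaka–Prasad reduction of its boron chelate then takes hydride on the α face, opposite the axial C10 methyl, to give the syn 4β,6β-diol.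

**Step 5**
Reactants: 12 (1R,2S,4aR,8S,8aS)-4a,8-dimethyl-2-(propan-2-yl)decahydronaphthalene-1,8-diol; 13 prop-2-enoyl chloride
Product: 14 (1R,2S,4aR,8S,8aS)-8-hydroxy-4a,8-dimethyl-2-(propan-2-yl)decahydronaphthalen-1-yl prop-2-enoate
Conditions: 13 (2 equiv), Et3N (3 equiv), DMAP (0.2 equiv), CH2Cl2, 0 °C → rt
Reagents that add atoms: none
Why: DMAP-catalysed esterification (nucleophilic acyl substitution) acylates only the secondary C6 hydroxyl because the tertiary C4 hydroxyl is inert under these conditions, and no stereocentre is touched.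

**Step 6**
Reactants: 15 benzene-1,2-diol
Product: 16 2-methoxyphenol
Conditions: MeI (1.0 equiv), K2CO3 (1.0 equiv), acetone, reflux
Reagents that add atoms: iodomethane, CI
Why: Williamson ether synthesis with one equivalent of MeI gives mainly the monomethyl ether, and unreacted diol and the dimethyl ether are removed by base extraction and distillation.

**Step 7**
Reactants: 16 2-methoxyphenol
Product: 19 5-bromo-2-methoxyphenol, via 2-methoxyphenyl acetate 17 (not isolated), via 5-bromo-2-methoxyphenyl acetate 18 (not isolated)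
Conditions: Ac2O (1.05 equiv), H2SO4 (cat.), MeCN, rt; NBS (1.05 equiv), rt; then MeOH, 60 °C
Reagents that add atoms: N-bromosuccinimide, O=C1CCC(=O)N1Br
Why: Electrophilic aromatic bromination in which transient O-acetylation leaves the methoxy group as the dominant director so that bromine enters para to it, followed by acid-catalysed methanolysis (transesterification) to free the phenol.

**Step 8**
Reactants: 14 (1R,2S,4aR,8S,8aS)-8-hydroxy-4a,8-dimethyl-2-(propan-2-yl)decahydronaphthalen-1-yl prop-2-enoate; 19 5-bromo-2-methoxyphenol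
Product: 20 (1R,2S,4aR,8S,8aS)-8-hydroxy-4a,8-dimethyl-2-(propan-2-yl)decahydronaphthalen-1-yl (2E)-3-(3-hydroxy-4-methoxyphenyl)prop-2-enoate
Conditions: 19 (1.2 equiv), Pd(OAc)2 (5 mol %), P(o-tol)3 (10 mol %), Et3N, DMF, 100 °C
Reagents that add atoms: none
Why: Mizoroki–Heck reaction of the aryl bromide with the acrylate, in which syn insertion and syn β-hydride elimination give the E alkene and the free phenol, the tertiary alcohol and the hindered ester are tolerated.

**Compound list**
1 | 3-methylcyclopent-2-en-1-one | CC1=CC(=O)CC1 | starting material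
2 | 2-(3-chloropropyl)-2-methyl-1,3-dioxolane (ethylene acetal of 5-chloropentan-2-one) | CC1(CCCCl)OCCO1 | starting material
3 | chlorido[3-(2-methyl-1,3-dioxolan-2-yl)propyl]magnesium | CC1(CCC[Mg]Cl)OCCO1 | intermediate
4 | (3R)-3-methyl-3-[3-(2-methyl-1,3-dioxolan-2-yl)propyl]cyclopentan-1-one | O=C1C[C@](C)(CCCC2(C)OCCO2)CC1 | intermediate
5 | (3R)-3-methyl-3-(4-oxopentyl)cyclopentan-1-one | O=C1C[C@](C)(CCCC(C)=O)CC1 | intermediate
6 | (3aR,7R,7aS)-7-hydroxy-3a,7-dimethyloctahydro-1H-inden-1-one (cis-fused, hydroxyl anti to the angular methyl) | O=C1[C@H]2[C@](C)(CCC[C@@]2(C)O)CC1 | intermediate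
7 | 2-methylpropanal | CC(C)C=O | starting material
8 | (E)-(2-methylpropylidene)hydrazine | CC(C)/C=N/N | intermediate
9 | 1-diazo-2-methylpropane | CC(C)C=[N+]=[N-] | intermediate
10 | (2RS,4aR,8R,8aS)-8-hydroxy-4a,8-dimethyl-2-(propan-2-yl)octahydronaphthalen-1(2H)-one (cis-fused, mixture of C7 epimers) | O=C1[C@H]2[C@](C)(CCC[C@@]2(C)O)CCC1C(C)C | intermediate
11 | (2S,4aR,8S,8aR)-8-hydroxy-4a,8-dimethyl-2-(propan-2-yl)octahydronaphthalen-1(2H)-one (4β-hydroxy-5α-eudesman-6-one) | O=C1[C@@H]2[C@](C)(CCC[C@]2(C)O)CC[C@H]1C(C)C | intermediate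
12 | (1R,2S,4aR,8S,8aS)-4a,8-dimethyl-2-(propan-2-yl)decahydronaphthalene-1,8-diol (eudesmane-4β,6β-diol) | O[C@H]1[C@@H]2[C@](C)(CCC[C@]2(C)O)CC[C@H]1C(C)C | intermediate
13 | prop-2-enoyl chloride | C=CC(=O)Cl | starting material
14 | (1R,2S,4aR,8S,8aS)-8-hydroxy-4a,8-dimethyl-2-(propan-2-yl)decahydronaphthalen-1-yl prop-2-enoate | C=CC(=O)O[C@H]1[C@@H]2[C@](C)(CCC[C@]2(C)O)CC[C@H]1C(C)C | intermediate
15 | benzene-1,2-diol | Oc1ccccc1O | starting material
16 | 2-methoxyphenol | COc1ccccc1O | intermediate
17 | 2-methoxyphenyl acetate | COc1ccccc1OC(C)=O | intermediate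
18 | 5-bromo-2-methoxyphenyl acetate | COc1ccc(Br)cc1OC(C)=O | intermediate
19 | 5-bromo-2-methoxyphenol | COc1ccc(Br)cc1O | intermediate
20 | (1R,2S,4aR,8S,8aS)-8-hydroxy-4a,8-dimethyl-2-(propan-2-yl)decahydronaphthalen-1-yl (2E)-3-(3-hydroxy-4-methoxyphenyl)prop-2-enoate | COc1ccc(/C=C/C(=O)O[C@H]2[C@@H]3[C@](C)(CCC[C@]3(C)O)CC[C@H]2C(C)C)cc1O | target

**Totals**
Total step count: 8. Longest linear sequence: 6 steps (steps 1, 2, 3, 4, 5, 8); the aryl branch is steps 6 and 7.

**Steps most likely to fail, with fallbacks**

Step 1. Grignard conjugate additions to five-membered β-methyl enones often give only moderate enantioselectivity. The fallback sets out from Grignard reagent 3, which is added 1,2 (THF, 0 °C) to purchased 3-methoxycyclopent-2-en-1-one F1. Cold dilute HCl work-up (Stork–Danheiser transposition) gives 3-[3-(2-methyl-1,3-dioxolan-2-yl)propyl]cyclopent-2-en-1-one F2. The methyl group is then delivered by conjugate addition of Me3Al catalysed by Cu(OTf)2 and a chiral NHC (THF, −78 °C), a combination with good precedent for 3-alkylcyclopentenones. This comes back to the route at 4, which is hydrolysed to 5 as in step 1.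

Step 3 (the proposed new ring expansion). The branched diazoalkane may decompose faster than it adds to the hindered ketone, or the Lewis acid may open the ketol. The fallback uses known chemistry and sets out from 6. Ring expansion with benzyl diazoacetate promoted by BF3·OEt2 (CH2Cl2, −78 → 0 °C, the less substituted α-carbon migrates) gives benzyl (2RS,4aR,8R,8aS)-8-hydroxy-4a,8-dimethyl-1-oxodecahydronaphthalene-2-carboxylate F3. C-Alkylation with 2-iodopropane (Cs2CO3, DMF, 50 °C) gives benzyl (2RS,4aR,8R,8aS)-8-hydroxy-4a,8-dimethyl-1-oxo-2-(propan-2-yl)decahydronaphthalene-2-carboxylate F4. Hydrogenolysis (H2, Pd/C, EtOAc) gives (2RS,4aR,8R,8aS)-8-hydroxy-4a,8-dimethyl-1-oxo-2-(propan-2-yl)decahydronaphthalene-2-carboxylic acid F5, which loses CO2 on gentle warming and comes back to the route at 10.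

Step 4. The preference for the trans-fused ketol 11 is argued from conformational analysis, not measured; the equilibrium may not favour it strongly, or the ketol may drain away by dehydration. The fallback sets out from 10 and uses the dehydration deliberately. TsOH (cat.) in toluene at 80 °C gives the conjugated enone (2S,4aR)-4a,8-dimethyl-2-(propan-2-yl)-3,4,4a,5,6,7-hexahydronaphthalen-1(2H)-one F6, with the isopropyl carbon equilibrating to the equatorial epimer. Luche reduction (NaBH4, CeCl3·7H2O, MeOH, −78 °C, hydride anti to the C10 methyl) gives (1R,2S,4aR)-4a,8-dimethyl-2-(propan-2-yl)-1,2,3,4,4a,5,6,7-octahydronaphthalen-1-ol F7. Hydroxyl-directed epoxidation (VO(acac)2, t-BuOOH, toluene) gives the β-epoxide (4S,5S,6R,7S,10R)-4,5-epoxyeudesman-6-ol F8. LiAlH4 (THF, reflux) opens it trans-diaxially at C5 (Fürst–Plattner rule), which sets 5α-H and 4β-OH and comes back to the route at 12.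

**Further compounds**
F1 | step 1 | 3-methoxycyclopent-2-en-1-one | COC1=CC(=O)CC1
F2 | step 1 | 3-[3-(2-methyl-1,3-dioxolan-2-yl)propyl]cyclopent-2-en-1-one | O=C1C=C(CCCC2(C)OCCO2)CC1
F3 | step 3 | benzyl (2RS,4aR,8R,8aS)-8-hydroxy-4a,8-dimethyl-1-oxodecahydronaphthalene-2-carboxylate | O=C1[C@H]2[C@](C)(CCC[C@@]2(C)O)CCC1C(=O)OCc1ccccc1
F4 | step 3 | benzyl (2RS,4aR,8R,8aS)-8-hydroxy-4a,8-dimethyl-1-oxo-2-(propan-2-yl)decahydronaphthalene-2-carboxylate | O=C1[C@H]2[C@](C)(CCC[C@@]2(C)O)CCC1(C(C)C)C(=O)OCc1ccccc1
F5 | step 3 | (2RS,4aR,8R,8aS)-8-hydroxy-4a,8-dimethyl-1-oxo-2-(propan-2-yl)decahydronaphthalene-2-carboxylic acid | O=C1[C@H]2[C@](C)(CCC[C@@]2(C)O)CCC1(C(C)C)C(=O)O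
F6 | step 4 | (2S,4aR)-4a,8-dimethyl-2-(propan-2-yl)-3,4,4a,5,6,7-hexahydronaphthalen-1(2H)-one | O=C1C2=C(C)CCC[C@]2(C)CC[C@H]1C(C)C
F7 | step 4 | (1R,2S,4aR)-4a,8-dimethyl-2-(propan-2-yl)-1,2,3,4,4a,5,6,7-octahydronaphthalen-1-ol | O[C@H]1C2=C(C)CCC[C@]2(C)CC[C@H]1C(C)C
F8 | step 4 | (4S,5S,6R,7S,10R)-4,5-epoxyeudesman-6-ol | O[C@H]1[C@@]23O[C@@]3(C)CCC[C@]2(C)CC[C@H]1C(C)C
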